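**Strategy.** The route rests on cutting the C9–C10 bond, the link between the two fully substituted carbons where ring B meets ring A and the spiro ether ring C. C10 lies next to C5 and the C6 oxygen, so α-damascone supplies ring A, C6–C8 and a C10=C1 alkene; C9 is made the β-carbon of a 3(2H)-furanone (ring C, carbonyl at C12) that already carries the spiro lactone ring D and C13. In one operation, iron-hydride hydrogen atom transfer turns the alkene into the C10 radical, which adds to C9, closing ring B and setting C9 and C10 under control of C8.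

Key step: step 9

**Remarks and assumptions**
- Labdane numbering is used: ring A = C1–C5, C10; ring B = C5–C10; ring C = O, C9, C11, C12, C13; ring D = C13, C14, C15, O, C16.
- Compound 1 is racemic and its ring stereocentre (later C5) is untouched until step 10, so 3, 4 and 15–19 are pairs of C5 epimers and their SMILES leave that carbon undefined; the key-step precursor 18 is therefore a C5-epimer pair, not a single isomer.
- The tertiary C13 hydroxyl is carried as a triethylsilyl ether through acid chloride formation and coupling, because a free α-hydroxy acid chloride would not be a workable reagent.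
- C13 is taken from (R)-malic acid rather than from an asymmetric oxidation of an itaconate, so that its configuration is fixed by a stereospecific alkylation.
- Assumption: (S)-DTBM-SEGPHOS is taken to give the (R) configuration at C8 in step 1; if the sense proved opposite, the (R)-ligand would be used.
- Assumption: the trans-fused 6-ketone (H5 anti to C20) is taken to be the more stable C5 epimer in step 10.

**Route**

Step 1
Reactants: 1 α-damascone (racemic); 2 ethynyl(triisopropyl)silane
Product: 3 (3R)-3-methyl-5-(triisopropylsilyl)-1-(2,6,6-trimethylcyclohex-2-en-1-yl)pent-4-yn-1-one (pair of C5 epimers)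
Conditions: [Rh(OAc)(C2H4)2]2 (2.5 mol %), (S)-DTBM-SEGPHOS (6 mol %), 2 (2 equiv), 1,4-dioxane, 80 °C
Reagents that add atoms: none
Why: Rhodium-catalysed asymmetric conjugate alkynylation of the (E)-enone, in which an alkynyl complex of monovalent rhodium inserts the enone, the bulky silyl group and ligand suppress alkyne dimerisation, and the ligand selects the enone face so that C8 should be set as R.

Step 2
Reactants: 3 silyl alkyne
Product: 4 (3R)-3-methyl-1-(2,6,6-trimethylcyclohex-2-en-1-yl)pent-4-yn-1-one (pair of C5 epimers)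
Conditions: Bu4NF (1.1 equiv), THF, 0 °C
Reagents that add atoms: none
Why: Fluoride-mediated protodesilylation of the alkynylsilane is fast at 0 °C and should leave the ketone and the C8 centre, which is not acidic, untouched.

Step 3
Reactants: 5 (R)-malic acid; 6 pivalaldehyde
Product: 7 2-[(2R,4R)-2-tert-butyl-5-oxo-1,3-dioxolan-4-yl]acetic acid
Conditions: TsOH·H2O (cat.), H2SO4 (cat.), pentane, reflux, azeotropic removal of water; recrystallisation
Reagents that add atoms: none
Why: Acid-catalysed acetalisation of the α-hydroxy acid unit gives the five-membered dioxolanone, and the cis isomer (tert-butyl and CH2CO2H on the same face) is the thermodynamic product and is purified by crystallisation, which sets the acetal carbon as R.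

Step 4
Reactants: 7 dioxolanone acid; 8 benzyl chloromethyl ether
Product: 9 2-[(2R,4S)-4-[(benzyloxy)methyl]-2-tert-butyl-5-oxo-1,3-dioxolan-4-yl]acetic acid
Conditions: LiN(SiMe3)2 (2.1 equiv), THF, −78 °C; then 8, −78 → −30 °C; aqueous HCl work-up
Reagents that add atoms: none
Why: Enolate alkylation by self-regeneration of the stereocentre: the carboxylate-enolate dianion is planar at C13 and the electrophile should enter anti to the tert-butyl group, so that C16 takes the place of the former hydrogen and C13 becomes quaternary with retention.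

Step 5
Reactants: 9 benzyloxymethyl dioxolanone acid
Product: 12 (3S)-3-hydroxy-5-oxooxolane-3-carboxylic acid, via hydroxymethyl dioxolanone acid 10 (not isolated), via itatartaric acid 11 (not isolated)
Conditions: H2 (1 atm), 10% Pd/C, EtOAc, rt; filter; then 2 M HCl, THF, 60 °C; evaporate
Reagents that add atoms: none
Why: Hydrogenolysis of the benzyl ether followed by acid hydrolysis of the acylal and spontaneous γ-lactonisation of the C16 hydroxyl onto the C15 acid, the only five-membered lactone available, with the quaternary C13 unable to epimerise.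

Step 6
Reactants: 12 hydroxy lactone acid
Product: 14 (3S)-5-oxo-3-[(triethylsilyl)oxy]oxolane-3-carbonyl chloride, via bis(triethylsilyl) derivative 13 (not isolated)
Conditions: Et3SiOTf (2.2 equiv), 2,6-lutidine (2.5 equiv), CH2Cl2, 0 °C; pentane, filter, concentrate; then (COCl)2 (1.1 equiv), DMF (cat.), CH2Cl2, 0 °C → rt
Reagents that add atoms: triethylsilyl trifluoromethanesulfonate, CC[Si](CC)(CC)OS(=O)(=O)C(F)(F)F; oxalyl chloride, O=C(Cl)C(Cl)=O
Why: Silylation of hydroxyl and acid, then conversion of the silyl ester into the acid chloride with oxalyl chloride and catalytic DMF under neutral conditions, which should leave the tertiary silyl ether and the lactone intact.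

Step 7
Reactants: 4 terminal alkyne; 14 acid chloride
Product: 15 (4S)-4-[(4R)-4-methyl-6-oxo-6-(2,6,6-trimethylcyclohex-2-en-1-yl)hex-2-ynoyl]-4-[(triethylsilyl)oxy]oxolan-2-one (pair of C5 epimers)
Conditions: PdCl2(PPh3)2 (2 mol %), CuI (4 mol %), Et3N (1.5 equiv), THF, rt
Reagents that add atoms: none
Why: Acyl Sonogashira coupling (oxidative addition of the acid chloride to zerovalent palladium, transmetalation from the copper acetylide, reductive elimination) forms C11–C12 without a strong base, so the enolisable C6 ketone and the lactone survive, and the acid chloride has no α-hydrogen and cannot form a ketene.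

Step 8
Reactants: 15 silyloxy ynone
Product: 18 (5S)-2-[(2R)-4-oxo-4-(2,6,6-trimethylcyclohex-2-en-1-yl)butan-2-yl]-1,7-dioxaspiro[4.4]non-2-ene-4,8-dione (pair of C5 epimers), via hydroxy ynone 16 (not isolated), via diethylamino enone 17 (not isolated)
Conditions: HF·pyridine, THF, 0 °C; NaHCO3 work-up; then Et2NH (1.2 equiv), EtOH, rt
Reagents that add atoms: none
Why: Fluoride removes the silyl group, diethylamine adds to the ynone, and the tertiary C13 hydroxyl displaces the amine by addition–elimination at C9 (net 5-endo-dig oxa-Michael closure) to give the 3(2H)-furanone ring C, with C8 and C13 untouched.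

Step 9
Reactants: 18 damascone-furanone-lactone
Product: 19 (8R,9R,10S,13S)-6,12-dioxo-9,13-epoxylabdan-15,16-olide (pair of C5 epimers)
Conditions: Fe(acac)3 (0.3 equiv), PhSiH3 (2.5 equiv), EtOH/(CH2OH)2 5:1, 0.02 M, 60 °C, Ar
Reagents that add atoms: none
Why: Fe(acac)3 and PhSiH3 form an iron hydride that gives a hydrogen atom to C1 of the electron-rich ring alkene, the tertiary C10 radical adds to C9 (β-carbon of the vinylogous ester C9=C11–C12=O), and the resulting C11 radical next to the ketone is reduced by divalent iron to the enolate and protonated by ethanol. The closest known reaction type is the iron-hydride hydrogen-atom-transfer reductive coupling of unactivated alkenes with enones (a Giese-type conjugate addition), which is established for intramolecular cases and for joining two fully substituted carbons through an early, long transition state. Ring B closes in the 6-exo-trig mode. C9 is controlled by C8: allylic 1,3-strain keeps H8 in the furanone plane eclipsing C9=C11, so the tether reaches the face that gives a chair with C17 equatorial, the ring C oxygen axial and C11 equatorial. C10 is fixed in the same chair, which places C1 equatorial and C20 axial for either C5 epimer (trans-decalone from the 5S half, cis-decalone from the 5R half), so both halves should differ only at C5. The step needs hydrogen atom transfer to C10=C1 rather than to the electron-poor furanone alkene and ring closure faster than reduction of the radical; the nucleophilic alkene, the electrophilic acceptor held 1,6 to the radical and high dilution should secure this.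

Step 10
Reactants: 19 tricyclic diketone (C5 epimers)
Product: 20 (5S,8R,9R,10S,13S)-6,12-dioxo-9,13-epoxylabdan-15,16-olide
Conditions: DBU (1 equiv), toluene, 60 °C
Reagents that add atoms: none
Why: Base-mediated enolisation of the C6 ketone equilibrates C5 to the trans-fused decalone (H5 axial, anti to C20), while C8 is not acidic, C9, C10 and C13 are quaternary, and opening of ring C by β-elimination is stereoelectronically disfavoured in the five-membered ring.

Step 11
Reactants: 20 trans-diketone
Product: 21 (5S,6R,8R,9R,10S,13S)-6,12-dihydroxy-9,13-epoxylabdan-15,16-olide (C12 configuration not defined)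
Conditions: NaBH4 (4 equiv), EtOH/THF 1:1, 0 °C → rt; aqueous NH4Cl
Reagents that add atoms: none
Why: Borohydride reduces both ketones and not the lactone; at C6 hydride should enter from the α-face because the β-face is blocked by the axial C19 and C20 methyls, giving the axial 6β-alcohol (R), and the C12 carbinol centre is removed in step 13.

Step 12
Reactants: 21 diol
Product: 22 12-O-(phenoxythiocarbonyl) derivative of 21
Conditions: PhOC(S)Cl (1.3 equiv), pyridine (3 equiv), DMAP (0.1 equiv), CH2Cl2, 0 °C → rt
Reagents that add atoms: O-phenyl chlorothionoformate, S=C(Cl)Oc1ccccc1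
Why: Thioacylation should occur at the exposed C12 hydroxyl on ring C, because the 6β-hydroxyl is shielded by two syn-axial methyls (C19, C20).

Step 13
Reactants: 22 thionocarbonate
Product: 23 (5S,6R,8R,9R,10S,13S)-6-hydroxy-9,13-epoxylabdan-15,16-olide
Conditions: Bu3SnH (2 equiv), AIBN (0.2 equiv), toluene, 100 °C
Reagents that add atoms: none
Why: Barton–McCombie deoxygenation: the stannyl radical adds to C=S, fragmentation gives the secondary C12 radical, which takes hydrogen from the stannane, and the neighbouring C–O bonds do not fragment.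

Step 14
Reactants: 23 hydroxy lactone
Product: 24 (5S,6R,8R,9R,10S,13S)-6-acetoxy-9,13-epoxylabdan-15,16-olide
Conditions: Ac2O (5 equiv), DMAP (1 equiv), pyridine, 50 °C
Reagents that add atoms: acetic anhydride, CC(=O)OC(C)=O
Why: DMAP-catalysed acylation forces esterification of the hindered axial alcohol with retention at C6 on a robust intermediate.

Step 15
Reactants: 24 acetoxy lactone
Product: 25 (5S,6R,8R,9R,10S,13S)-6-acetoxy-9,13:15,16-diepoxylabdan-15-ol (C15 anomers)
Conditions: i-Bu2AlH (1.2 equiv), CH2Cl2, −78 °C; aqueous KNaC4H4O6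
Reagents that add atoms: none
Why: Partial reduction of the γ-lactone to the lactol: the lactone carbonyl is more electrophilic than the hindered axial acetate and its tetrahedral aluminate is stable at −78 °C, so reduction should stop at the hemiacetal.

Step 16
Reactants: 25 lactol
Product: 27 (5S,6R,8R,9R,10S,13S)-6-acetoxy-9,13:15,16-diepoxylabd-14-ene (the target), via anomeric mesylate 26 (not isolated)
Conditions: MsCl (1.5 equiv), Et3N (6 equiv), CH2Cl2, −20 °C → reflux; chromatography on Et3N-deactivated silica
Reagents that add atoms: none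
Why: Lactol dehydration through the anomeric mesylate, which ionises and loses H14 (the only β-hydrogen) to the amine to give the C14=C15 enol ether; the medium stays basic, so the acid-labile allylic C13–O bond and the acetate should survive.

**Compound list**

1 | α-damascone, (E)-1-(2,6,6-trimethylcyclohex-2-en-1-yl)but-2-en-1-one, racemic | C/C=C/C(=O)C1C(C)=CCCC1(C)C | starting material
2 | ethynyl(triisopropyl)silane | C#C[Si](C(C)C)(C(C)C)C(C)C | starting material
3 | (3R)-3-methyl-5-(triisopropylsilyl)-1-(2,6,6-trimethylcyclohex-2-en-1-yl)pent-4-yn-1-one, C5 epimers | C[C@H](CC(=O)C1C(C)=CCCC1(C)C)C#C[Si](C(C)C)(C(C)C)C(C)C | intermediate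
4 | (3R)-3-methyl-1-(2,6,6-trimethylcyclohex-2-en-1-yl)pent-4-yn-1-one, C5 epimers | C[C@H](CC(=O)C1C(C)=CCCC1(C)C)C#C | intermediate
5 | (R)-malic acid | OC(=O)[C@@H](CC(=O)O)O | starting material
6 | pivalaldehyde | CC(C)(C)C=O | starting material
7 | 2-[(2R,4R)-2-tert-butyl-5-oxo-1,3-dioxolan-4-yl]acetic acid | CC(C)(C)[C@H]1OC(=O)[C@@H](CC(=O)O)O1 | intermediate
8 | benzyl chloromethyl ether | ClCOCc1ccccc1 | starting material
9 | 2-[(2R,4S)-4-[(benzyloxy)methyl]-2-tert-butyl-5-oxo-1,3-dioxolan-4-yl]acetic acid | CC(C)(C)[C@H]1OC(=O)[C@@](COCc2ccccc2)(CC(=O)O)O1 | intermediate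
10 | 2-[(2R,4S)-2-tert-butyl-4-(hydroxymethyl)-5-oxo-1,3-dioxolan-4-yl]acetic acid | CC(C)(C)[C@H]1OC(=O)[C@@](CO)(CC(=O)O)O1 | intermediate
11 | (2S)-2-hydroxy-2-(hydroxymethyl)butanedioic acid (itatartaric acid) | OC(=O)[C@@](CO)(CC(=O)O)O | intermediate
12 | (3S)-3-hydroxy-5-oxooxolane-3-carboxylic acid | O=C(O)[C@@]1(CC(=O)OC1)O | intermediate
13 | triethylsilyl (3S)-5-oxo-3-[(triethylsilyl)oxy]oxolane-3-carboxylate | CC[Si](CC)(CC)OC(=O)[C@@]1(CC(=O)OC1)O[Si](CC)(CC)CC | intermediate
14 | (3S)-5-oxo-3-[(triethylsilyl)oxy]oxolane-3-carbonyl chloride | ClC(=O)[C@@]1(CC(=O)OC1)O[Si](CC)(CC)CC | intermediate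
15 | (4S)-4-[(4R)-4-methyl-6-oxo-6-(2,6,6-trimethylcyclohex-2-en-1-yl)hex-2-ynoyl]-4-[(triethylsilyl)oxy]oxolan-2-one, C5 epimers | C[C@H](CC(=O)C1C(C)=CCCC1(C)C)C#CC(=O)[C@@]1(CC(=O)OC1)O[Si](CC)(CC)CC | intermediate
16 | (4S)-4-hydroxy-4-[(4R)-4-methyl-6-oxo-6-(2,6,6-trimethylcyclohex-2-en-1-yl)hex-2-ynoyl]oxolan-2-one, C5 epimers | C[C@H](CC(=O)C1C(C)=CCCC1(C)C)C#CC(=O)[C@@]1(CC(=O)OC1)O | intermediate
17 | diethylamine adduct of 16 at C9 (3-diethylamino enone), C5 epimers | C[C@H](CC(=O)C1C(C)=CCCC1(C)C)C(=CC(=O)[C@@]1(CC(=O)OC1)O)N(CC)CC | intermediate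
18 | (5S)-2-[(2R)-4-oxo-4-(2,6,6-trimethylcyclohex-2-en-1-yl)butan-2-yl]-1,7-dioxaspiro[4.4]non-2-ene-4,8-dione, C5 epimers (key-step precursor) | O=C(C[C@@H](C)C1=CC(=O)[C@@]2(CC(=O)OC2)O1)C1C(C)=CCCC1(C)C | intermediate
19 | (8R,9R,10S,13S)-6,12-dioxo-9,13-epoxylabdan-15,16-olide, C5 epimers (key-step product) | O=C1C[C@@H](C)[C@]2(CC(=O)[C@@]3(CC(=O)OC3)O2)[C@@]2(C)CCCC(C)(C)C12 | intermediate
20 | (5S,8R,9R,10S,13S)-6,12-dioxo-9,13-epoxylabdan-15,16-olide | O=C1C[C@@H](C)[C@]2(CC(=O)[C@@]3(CC(=O)OC3)O2)[C@@]2(C)CCCC(C)(C)[C@H]12 | intermediate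
21 | (5S,6R,8R,9R,10S,13S)-6,12-dihydroxy-9,13-epoxylabdan-15,16-olide, C12 undefined | O[C@@H]1C[C@@H](C)[C@]2(CC(O)[C@@]3(CC(=O)OC3)O2)[C@@]2(C)CCCC(C)(C)[C@H]12 | intermediate
22 | 12-O-(phenoxythiocarbonyl) derivative of 21 | O[C@@H]1C[C@@H](C)[C@]2(CC(OC(=S)Oc4ccccc4)[C@@]3(CC(=O)OC3)O2)[C@@]2(C)CCCC(C)(C)[C@H]12 | intermediate
23 | (5S,6R,8R,9R,10S,13S)-6-hydroxy-9,13-epoxylabdan-15,16-olide | O[C@@H]1C[C@@H](C)[C@]2(CC[C@@]3(CC(=O)OC3)O2)[C@@]2(C)CCCC(C)(C)[C@H]12 | intermediate
24 | (5S,6R,8R,9R,10S,13S)-6-acetoxy-9,13-epoxylabdan-15,16-olide | CC(=O)O[C@@H]1C[C@@H](C)[C@]2(CC[C@@]3(CC(=O)OC3)O2)[C@@]2(C)CCCC(C)(C)[C@H]12 | intermediate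
25 | (5S,6R,8R,9R,10S,13S)-6-acetoxy-9,13:15,16-diepoxylabdan-15-ol, C15 anomers | CC(=O)O[C@@H]1C[C@@H](C)[C@]2(CC[C@@]3(CC(O)OC3)O2)[C@@]2(C)CCCC(C)(C)[C@H]12 | intermediate
26 | 15-O-methanesulfonyl derivative of 25 | CC(=O)O[C@@H]1C[C@@H](C)[C@]2(CC[C@@]3(CC(OS(C)(=O)=O)OC3)O2)[C@@]2(C)CCCC(C)(C)[C@H]12 | intermediate
27 | (5S,6R,8R,9R,10S,13S)-6-acetoxy-9,13:15,16-diepoxylabd-14-ene | CC(=O)O[C@@H]1C[C@@H](C)[C@]2(CC[C@@]3(C=COC3)O2)[C@@]2(C)CCCC(C)(C)[C@H]12 | target

**Count.** Total: 16 steps. Longest linear sequence: 14 steps (steps 3–16, from (R)-malic acid); the α-damascone branch joins at step 7.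

**Steps most likely to fail**

Step 9. The C10 radical may be reduced before it reaches the congested C9, or the closure may pass through more than one geometry so that facial control at C9 is lost. The fallback sets out from 15 and comes back at 19. The same Fe(acac)3/PhSiH3 conditions would be applied to the silyl-protected ynone 15, where the radical adds 6-exo-dig to the unhindered sp carbon C9 and no configuration is created there. This would give the ring B enone 13-(triethylsilyloxy)-6,12-dioxolabd-9(11)-en-15,16-olide F1. HF·pyridine would then free the hydroxy enone 13-hydroxy-6,12-dioxolabd-9(11)-en-15,16-olide F2. Camphorsulfonic acid in CH2Cl2 would close ring C by acid-catalysed oxa-Michael addition of the C13 hydroxyl to C9 under equilibrium control (oxygen axial), giving 19.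

Step 12. The lactone acyl group may migrate to the C12 hydroxyl under the basic acylation conditions, or both hydroxyls may be thioacylated. The fallback sets out from 20 and comes back at 23, and avoids a C12 alcohol altogether. Ethane-1,2-dithiol and BF3·OEt2 in CH2Cl2 at 0 °C would convert the C12 ketone of 20 (the C6 ketone being far more hindered) into the 12-spiro-1,3-dithiolane of 6-oxo-9,13-epoxylabdan-15,16-olide F3. Acetone-deactivated Raney Ni in EtOH would desulfurise this to 6-oxo-9,13-epoxylabdan-15,16-olide F4. NaBH4 would then reduce the C6 ketone from the α-face to give 23.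

Step 15. The hydride may also cleave the C6 acetate or carry the lactol on to the diol. The fallback sets out from 23 and comes back at 27. The lactone of 23 would be reduced before acetylation with excess i-Bu2AlH at −78 °C to the lactol alcohol 9,13:15,16-diepoxylabdane-6,15-diol F5. Ac2O, DMAP and pyridine would give the 6,15-diacetate F6. Me3SiOTf and i-Pr2NEt in CH2Cl2 at −78 °C would then ionise the anomeric acetate and remove H14 to give 27.

**Further compounds**

F1 | step 9 | (8R,10S,13S)-13-(triethylsilyloxy)-6,12-dioxolabd-9(11)-en-15,16-olide, C5 epimers, alkene geometry undefined | O=C1C[C@@H](C)C(=CC(=O)[C@@]2(CC(=O)OC2)O[Si](CC)(CC)CC)[C@@]2(C)CCCC(C)(C)C12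
F2 | step 9 | (8R,10S,13S)-13-hydroxy-6,12-dioxolabd-9(11)-en-15,16-olide, C5 epimers, alkene geometry undefined | O=C1C[C@@H](C)C(=CC(=O)[C@@]2(CC(=O)OC2)O)[C@@]2(C)CCCC(C)(C)C12
F3 | step 12 | 12-spiro-1,3-dithiolane of (5S,8R,9R,10S,13S)-6-oxo-9,13-epoxylabdan-15,16-olide | O=C1C[C@@H](C)[C@]2(CC3(SCCS3)[C@@]4(CC(=O)OC4)O2)[C@@]2(C)CCCC(C)(C)[C@H]12
F4 | step 12 | (5S,8R,9R,10S,13S)-6-oxo-9,13-epoxylabdan-15,16-olide | O=C1C[C@@H](C)[C@]2(CC[C@@]3(CC(=O)OC3)O2)[C@@]2(C)CCCC(C)(C)[C@H]12
F5 | step 15 | (5S,6R,8R,9R,10S,13S)-9,13:15,16-diepoxylabdane-6,15-diol, C15 anomers | O[C@@H]1C[C@@H](C)[C@]2(CC[C@@]3(CC(O)OC3)O2)[C@@]2(C)CCCC(C)(C)[C@H]12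
F6 | step 15 | 6,15-diacetate of F5 | CC(=O)O[C@@H]1C[C@@H](C)[C@]2(CC[C@@]3(CC(OC(C)=O)OC3)O2)[C@@]2(C)CCCC(C)(C)[C@H]12
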